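## Analysis of the target

The target is a cembrane-type diterpenoid: a 14-membered carbocycle, numbered here from the acetoxy carbon C1 through C4(Me)=C5–C6=C7(iPr) to the carbinol C10 and the ether carbons C11 and C14(Me). An oxygen bridges C11 and C14, so a 2,5-disubstituted oxolane (O, C11, C12, C13, C14) sits inside a 15-oxabicyclo[10.2.1]pentadecane. The four stereocentres (1R, 10S, 11R, 14S) form one array: the secondary acetate C1 next to the quaternary ether carbon C14, and the tertiary carbinol C10 next to the ether methine C11, with the appendages C1 and C10 cis on the oxolane. The other ring carbons carry a conjugated diene of two trisubstituted alkenes. C4=C5 is E; C6=C7 is E by the sequence rule but holds the ring carbons C5 and C8 cis, with the isopropyl group outside. The diene is sensitive to acid, electrophilic oxidants, dissolving metals and allylic transposition; the tertiary alcohol can ionise; the acetate tolerates neither hydride nor carbanions. The difficulty is threefold: a stereotetrad with two fully substituted oxygenated carbons, closure of the 14-membered ring beside it, and the diene geometry. The strategy rests on the two O–C–C–O pairs C1/C14 and C11/C10 that flank the cis-oxolane and share its oxygen. They are the imprint of two syn dioxygenations of the Z-trisubstituted alkenes C1=C14 and C10=C11 of a 1,5-diene, with the C14 oxygen delivered to C11.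

## Retrosynthetic reasoning

**31 to 30.** The acetyl C–O bond is cut last. C1–OH is the only secondary hydroxyl of 30 and the C10 hydroxyl is tertiary, so selective acylation is safe, and the ester never meets hydride or carbanions.

**30 to 29 to 28 (ring bond C8–C9).** C9 is the primary carbon beside the tertiary carbinol. The C9/C10 diol closes to a terminal epoxide with retention at C10, and attack at C9 regenerates the C10 oxygen without touching a stereocentre. C8 is allylic, so a phenylsulfonyl group there gives the carbanion and is later exchanged for hydrogen. The forward steps must close a 14-membered ring at a neopentyl-like CH2 and then deliver hydride to C8 without moving the diene. Only one sulfone is placed on the diene unit: a C3,C8-bis-sulfone could not be deprotonated site-selectively, and reductive cleavage of one sulfonyl group would expel the other across the diene.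

**28 to 26 to 20 + 24 (C5–C6 and C4–CH3).** The diene is cut in its middle between two stereodefined alkenyl partners. Syn carbometalation of the terminal alkyne of 20 gives E at C4=C5. The ring-cis C6=C7 alkene arrives in iodide 24, made in two steps from 21 by anti carbometalation. Both geometries thus come from stereospecific additions to alkynes and not from olefination of ketones.

**20 to 19 to 17 + 18 (C2–C3).** C2 is the terminal carbon of the C1–C2 epoxide, and the propargylic anion of 18 brings C3–C5. Attack at C2 leaves the C1–O bond and configuration alone, and no group has to be removed afterwards.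

**17 to 15 to 14.** The epoxide comes from the 1,2-diol, and the diol from reductive removal of the auxiliary. The acyl carbon of 14 becomes the electrophilic CH2 (C2), and the sultam 10 is recovered.

**14 to 12 (key disconnection).** The four C–O bonds at C1, C14, C11 and C10 are cut together, which takes the oxolane back to the Z,Z-1,5-dienoyl sultam 12. One operation then makes the ring and all four stereocentres. Relative configuration comes from alkene geometry and the enforced cis closure; absolute configuration comes from 10.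

**12 to 1.** The imide bond leads to acid 9 and sultam 10. Ester 8 comes from ynoate 7 by syn addition of methyl (C14–CH3, fixing Z at C1=C14). Ynoate 7 comes from alkyne 6 by C-acylation (C1–C2). The C10=C11 alkene of 4 comes from aldehyde 2 and phosphonate 3 by Z-selective olefination. Aldehyde 2 comes from 1.

## Alternatives that were turned down

**Alternative 1: transannular cascade of a macrocyclic bis-epoxide.**
- Disconnection: the O–C14 and C10–OH bonds, on the closed macrocycle.
- Forward key step: under mild aqueous acid the activated C1–C14 epoxide of bis-epoxide A1 is attacked at C14 by the oxygen of the C10–C11 epoxide, and hydration at C10 gives the diol A2 (identical with 30).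
- For: both epoxides derive from E ring alkenes of a simple cembratetraene, no protecting group is needed, and the endgame is very short. On step count it is stronger than the chosen route.
- Against: A1 must be made enantiopure, with two remote epoxides of matched sense, on a flexible ring without a directing hydroxyl and next to a diene that competes for electrophilic oxidants. The cascade has no built-in direction: the C1–C14 epoxide can equally attack the activated C10–C11 epoxide, which leads to an oxane or to stereoisomeric diols. The diene and hydride shifts can also intercept the cations. All four stereocentres would hang on the last step of the most valuable intermediate.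
- Comparison: the chosen strategy gives up brevity but fixes the stereotetrad early, on an acyclic substrate, by stereospecific syn additions.

**Alternative 2: (4+3) furan–oxyallyl cycloadduct as template.**
- Disconnection: the C14–C1 and C11–C10 bonds.
- Forward key step: 2-methylfuran A3 and the allyl cation released from the chiral mixed acetal A4 by a silyl triflate combine to the oxabicyclic ketone A5.
- For: the bicycle guarantees the cis-oxolane, three stereocentres arise in one step from very cheap materials, and the reaction type is well established. In convergence and cost it is stronger.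
- Against: A5 has a C1–C9 bond and a C9 ketone that the target lacks. The bridge must be cut, C9 reduced to CH2, C12=C13 hydrogenated, C10 hydroxylated with separate stereocontrol, and the phenylethyl ether exchanged for acetate before the diene exists. The regiochemistry is also adverse: the methyl-bearing furan carbon must bond to the alkoxy terminus and create a quaternary centre beside it.
- Comparison: the chosen key step delivers C1 and C10 at the correct oxidation level, with both hydroxyls already differentiated.

**Alternative 3: sulfonium ylide [2,3]-shift for ring closure.**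
- Disconnection: the C8–C9 bond together with the C6=C7 π bond.
- Forward key step: dirhodium-catalysed decomposition of diazoketone A6 gives a carbenoid that is trapped by the sulfur on C6; the [2,3]-shift of the ylide gives the 14-membered ketone A7.
- For: ring closure goes through an easier S–C bond formation followed by ring expansion, the ring-cis alkene forms in the same event, and the α-keto sulfide is cleaved easily. On ring closure it is stronger than the chosen route, whose weakest steps are 18 and 19.
- Against: it does not address the stereotetrad. C10 is left as a ketone, so the tertiary carbinol needs a late methyl addition of uncertain facial sense on a macrocycle, and the oxolane with C1, C11 and C14 must come from other chemistry. The carbenoid can also cyclopropanate the alkenes, and the alkene geometry depends on ring conformation, not on a stereospecific rule.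
- Comparison: the chosen strategy sets C10 together with C11 and accepts a harder macrocyclisation.

Key step: step 9

Assumption: the face selectivity of step 9 is taken to follow the established model for N-enoyl camphorsultams, and metalated forms of a reactant (acetylides, phosphonate and sulfonyl carbanions, the sodium salt of 10) are written into the conditions and not counted as separate intermediates.

## Route

Step 1
Reactants: 1 pent-4-yn-1-ol
Product: 2 pent-4-ynal
Conditions: TEMPO (cat.), PhI(OAc)2, CH2Cl2, 23 °C
Reagents that add atoms: none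
Why: Nitroxyl-catalysed oxidation stops at the aldehyde and leaves the terminal alkyne untouched; the volatile aldehyde is used as a solution.

Step 2
Reactants: 2 pent-4-ynal; 3 methyl 2-[bis(2,2,2-trifluoroethoxy)phosphoryl]propanoate
Product: 4 methyl (2Z)-2-methylhept-2-en-6-ynoate
Conditions: 3, KN(SiMe3)2, 18-crown-6, THF, −78 °C; then 2
Reagents that add atoms: none
Why: Still–Gennari olefination: the electron-poor phosphonate under dissociating conditions should give the trisubstituted Z-enoate, which fixes the geometry of the future C10=C11 alkene (ester carbon C9 cis to C12).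

Step 3
Reactants: 4 methyl (2Z)-2-methylhept-2-en-6-ynoate
Product: 5 (2Z)-2-methylhept-2-en-6-yn-1-ol
Conditions: i-Bu2AlH, CH2Cl2, −78 °C; potassium sodium tartrate work-up
Reagents that add atoms: none
Why: Two hydride equivalents reduce the conjugated ester to the allylic alcohol at low temperature without touching alkene geometry or the alkyne.

Step 4
Reactants: 5 (2Z)-2-methylhept-2-en-6-yn-1-ol
Product: 6 tert-butyl{[(2Z)-2-methylhept-2-en-6-yn-1-yl]oxy}diphenylsilane
Conditions: TBDPSCl, imidazole, DMF, 23 °C
Reagents that add atoms: tert-butyl(chloro)diphenylsilane, CC(C)(C)[Si](Cl)(c1ccccc1)c1ccccc1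
Why: Standard silylation; this ether tolerates organolithium, cuprate, hydroxide, permanganate in acetic acid and borohydride, and is removed by fluoride in step 13.

Step 5
Reactants: 6 tert-butyl{[(2Z)-2-methylhept-2-en-6-yn-1-yl]oxy}diphenylsilane
Product: 7 methyl (6Z)-8-{[tert-butyl(diphenyl)silyl]oxy}-7-methyloct-6-en-2-ynoate
Conditions: n-BuLi, THF, −78 °C; ClCO2Me, −78 → 0 °C
Reagents that add atoms: methyl chloroformate, COC(=O)Cl
Why: C-acylation of the lithium acetylide introduces C2 at the carboxyl oxidation level.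

Step 6
Reactants: 7 methyl (6Z)-8-{[tert-butyl(diphenyl)silyl]oxy}-7-methyloct-6-en-2-ynoate
Product: 8 methyl (2Z,6Z)-8-{[tert-butyl(diphenyl)silyl]oxy}-3,7-dimethylocta-2,6-dienoate
Conditions: Me2CuLi (from MeLi and CuI), THF, −78 °C; MeOH/NH4Cl quench at −78 °C
Reagents that add atoms: lithium dimethylcuprate, [Li+].C[Cu-]C
Why: Conjugate addition of a Gilman cuprate to an alk-2-ynoate is a syn carbocupration; protonation at low temperature with retention puts the new methyl cis to H and the chain (C13) cis to the ester, which is the Z geometry needed at C1=C14.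

Step 7
Reactants: 8 methyl (2Z,6Z)-8-{[tert-butyl(diphenyl)silyl]oxy}-3,7-dimethylocta-2,6-dienoate
Product: 9 (2Z,6Z)-8-{[tert-butyl(diphenyl)silyl]oxy}-3,7-dimethylocta-2,6-dienoic acid
Conditions: LiOH, THF/MeOH/H2O, 40 °C; then 1 M HCl to pH 3
Reagents that add atoms: lithium hydroxide, [Li+].[OH-]
Why: Saponification of the hindered conjugated ester; the β,β-disubstituted enoate has no easy path to isomerise under these conditions and the silyl ether survives.

Step 8
Reactants: 9 (2Z,6Z)-8-{[tert-butyl(diphenyl)silyl]oxy}-3,7-dimethylocta-2,6-dienoic acid; 10 (2S)-bornane-10,2-sultam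
Product: 12 N-[(2Z,6Z)-8-{[tert-butyl(diphenyl)silyl]oxy}-3,7-dimethylocta-2,6-dienoyl]-(2S)-bornane-10,2-sultam, via acid chloride 11 (not isolated)
Conditions: 9, Me2C=C(Cl)NMe2, CH2Cl2, 0 °C; then 10, NaH, THF, 0 → 23 °C
Reagents that add atoms: none
Why: The α-chloroenamine forms the acid chloride under neutral conditions, avoiding HCl and amine bases that could scramble the Z alkene; N-acylation of the sodium salt of the sultam is the standard entry to N-enoyl camphorsultams.

Step 9
Reactants: 12 N-[(2Z,6Z)-8-{[tert-butyl(diphenyl)silyl]oxy}-3,7-dimethylocta-2,6-dienoyl]-(2S)-bornane-10,2-sultam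
Product: 14 N-[(2S)-2-{(2S,5R)-5-[(2S)-1-{[tert-butyl(diphenyl)silyl]oxy}-2-hydroxypropan-2-yl]-2-methyloxolan-2-yl}-2-hydroxyacetyl]-(2S)-bornane-10,2-sultam, via cyclic manganate diester 13 (not isolated)
Conditions: KMnO4 (aq), AcOH, acetone/H2O, −35 → −10 °C; Na2S2O5 work-up
Reagents that add atoms: potassium permanganate, [K+].[O-][Mn](=O)(=O)=O
Why: Permanganate (heptavalent manganese) adds suprafacially (3+2) to the electron-poor enoyl alkene C1=C14, which reacts faster than the electron-richer C10=C11 alkene, to give the cyclic manganate diester 13 (pentavalent manganese). One oxo ligand and the C14-bound oxygen of 13 then add suprafacially across C10=C11 in an intramolecular (3+2) step whose bicyclic transition state can only place C1 and C10 on the same side of the new ring; this closes the oxolane by a formal 5-exo delivery of the C14 oxygen to C11, and hydrolysis of the manganese–oxygen bonds on reductive work-up leaves the C1 and C10 hydroxyls. The closest known reaction type is the permanganate oxidative cyclisation of 1,5-dienes and of N-(2,6-dienoyl) camphorsultams to cis-2,5-bis(hydroxyalkyl)oxolanes, applied here to a Z,Z-configured, doubly trisubstituted diene. C1 and C14 are set in the first addition: their relative configuration follows from the Z geometry of C1=C14, and their absolute configuration from the sultam, whose s-cis enoyl rotamer with C=O anti to the SO2 group should be attacked on the Cα-si face, anti to the nitrogen lone pair, giving S at C1 of 14. C11 follows from the enforced cis closure relative to C14, and C10 from syn addition to the Z-configured C10=C11 alkene. The step needs site selectivity for the first attack (secured by conjugation to the imide), cyclisation of 13 in preference to hydrolysis or over-oxidation (1,5-spacing, low temperature, acetic acid buffer) and face selectivity (the auxiliary; the (2R)-sultam would be used if the sense proved opposite).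

Step 10
Reactants: 14 N-[(2S)-2-{(2S,5R)-5-[(2S)-1-{[tert-butyl(diphenyl)silyl]oxy}-2-hydroxypropan-2-yl]-2-methyloxolan-2-yl}-2-hydroxyacetyl]-(2S)-bornane-10,2-sultam
Product: 15 (1R)-1-{(2S,5R)-5-[(2S)-1-{[tert-butyl(diphenyl)silyl]oxy}-2-hydroxypropan-2-yl]-2-methyloxolan-2-yl}ethane-1,2-diol
Conditions: NaBH4, THF/H2O, 0 → 23 °C
Reagents that add atoms: none
Why: Borohydride attacks the activated imide carbonyl and reduces the released aldehyde to the primary alcohol; C1 is not epimerised and the auxiliary is recovered.

Step 11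
Reactants: 15 (1R)-1-{(2S,5R)-5-[(2S)-1-{[tert-butyl(diphenyl)silyl]oxy}-2-hydroxypropan-2-yl]-2-methyloxolan-2-yl}ethane-1,2-diol
Product: 17 (2S)-1-{[tert-butyl(diphenyl)silyl]oxy}-2-{(2R,5S)-5-methyl-5-[(2R)-oxiran-2-yl]oxolan-2-yl}propan-2-ol, via primary tosylate 16 (not isolated)
Conditions: TsCl, Et3N, Bu2SnO (cat.), CH2Cl2, 0 °C; then K2CO3, MeOH, 0 °C
Reagents that add atoms: none
Why: Tin-acetal-catalysed sulfonylation is selective for the primary hydroxyl of the 1,2-diol; base then closes the oxirane by attack of the C1 alkoxide on C2, so the C1–O bond and configuration are retained.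

Step 12
Reactants: 17 (2S)-1-{[tert-butyl(diphenyl)silyl]oxy}-2-{(2R,5S)-5-methyl-5-[(2R)-oxiran-2-yl]oxolan-2-yl}propan-2-ol; 18 1-(trimethylsilyl)propyne
Product: 19 (2S)-1-{[tert-butyl(diphenyl)silyl]oxy}-2-{(2R,5S)-5-[(1R)-1-hydroxy-5-(trimethylsilyl)pent-4-yn-1-yl]-5-methyloxolan-2-yl}propan-2-ol
Conditions: 18, n-BuLi, THF, −78 °C; then 17, DMPU, −78 → 0 °C
Reagents that add atoms: none
Why: The propargylic lithium reagent from 18 opens the monosubstituted epoxide at the terminal carbon C2 (SN2), forming C2–C3 and leaving C1 untouched; the silyl group favours the propargyl over the allenyl product, and one extra equivalent deprotonates the tertiary hydroxyl.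

Step 13
Reactants: 19 (2S)-1-{[tert-butyl(diphenyl)silyl]oxy}-2-{(2R,5S)-5-[(1R)-1-hydroxy-5-(trimethylsilyl)pent-4-yn-1-yl]-5-methyloxolan-2-yl}propan-2-ol
Product: 20 (2S)-2-{(2R,5S)-5-[(1R)-1-hydroxypent-4-yn-1-yl]-5-methyloxolan-2-yl}propane-1,2-diol
Conditions: Bu4NF, THF, 23 °C; NH4Cl work-up
Reagents that add atoms: none
Why: Fluoride cleaves the alkynyl C–Si bond and the primary silyl ether in one operation, giving the terminal alkyne and the C9/C10 diol.

Step 14
Reactants: 21 prop-2-yn-1-ol
Product: 22 (2Z)-3-iodo-2-(propan-2-yl)prop-2-en-1-ol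
Conditions: i-PrMgCl, CuI (cat.), THF, 0 → 23 °C; then I2, −40 → 0 °C
Reagents that add atoms: isopropylmagnesium chloride, CC(C)[Mg]Cl; iodine, II
Why: Copper-catalysed carbomagnesiation of propargyl alcohol is an anti addition through a five-membered magnesium alkoxide chelate, with isopropyl on the internal carbon; iodinolysis with retention gives the Z-iodide (I cis to CH2OH), the ring-cis geometry needed at C6=C7.

Step 15
Reactants: 22 (2Z)-3-iodo-2-(propan-2-yl)prop-2-en-1-ol
Product: 24 {[(2Z)-3-iodo-2-(propan-2-yl)prop-2-en-1-yl]sulfonyl}benzene, via allylic mesylate 23 (not isolated)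
Conditions: MsCl, Et3N, CH2Cl2, −20 °C; then PhSO2Na, DMF, 23 °C
Reagents that add atoms: sodium benzenesulfinate, [Na+].[O-]S(=O)c1ccccc1
Why: The allylic mesylate is displaced (SN2) by the sulfur of the sulfinate; the vinyl iodide is inert.

Step 16
Reactants: 20 (2S)-2-{(2R,5S)-5-[(1R)-1-hydroxypent-4-yn-1-yl]-5-methyloxolan-2-yl}propane-1,2-diol; 24 {[(2Z)-3-iodo-2-(propan-2-yl)prop-2-en-1-yl]sulfonyl}benzene
Product: 26 (2S)-2-{(2R,5S)-5-[(1R,4E,6Z)-1-hydroxy-4-methyl-8-(phenylsulfonyl)-7-(propan-2-yl)octa-4,6-dien-1-yl]-5-methyloxolan-2-yl}propane-1,2-diol, via alkenylalane 25 (not isolated)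
Conditions: Me3Al, Cp2ZrCl2, ClCH2CH2Cl, 0 → 23 °C; volatiles removed; then 24, Pd(PPh3)4 (cat.), ZnCl2, THF, 23 °C
Reagents that add atoms: trimethylaluminium, C[Al](C)C
Why: Zirconium-catalysed carboalumination adds methyl and aluminium syn across the terminal alkyne, with methyl on the internal carbon (E at C4=C5); the alkenylalane is then cross-coupled with iodide 24 under palladium/zinc catalysis (Negishi coupling) with retention at both alkenes, forming C5–C6. The hydroxyls are carried as aluminium alkoxides.

Step 17
Reactants: 26 (2S)-2-{(2R,5S)-5-[(1R,4E,6Z)-1-hydroxy-4-methyl-8-(phenylsulfonyl)-7-(propan-2-yl)octa-4,6-dien-1-yl]-5-methyloxolan-2-yl}propane-1,2-diol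
Product: 28 (1R,4E,6Z)-4-methyl-1-{(2S,5R)-2-methyl-5-[(2S)-2-methyloxiran-2-yl]oxolan-2-yl}-8-(phenylsulfonyl)-7-(propan-2-yl)octa-4,6-dien-1-ol, via primary tosylate 27 (not isolated)
Conditions: TsCl, Et3N, Bu2SnO (cat.), CH2Cl2, 0 °C; then K2CO3, MeOH, 0 °C
Reagents that add atoms: none
Why: The stannylene acetal forms only at the 1,2-diol and directs sulfonylation to the primary C9 hydroxyl; the tertiary C10 alkoxide then displaces the sulfonate, so C10 keeps its configuration and the isolated C1 hydroxyl does not react.

Step 18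
Reactants: 28 (1R,4E,6Z)-4-methyl-1-{(2S,5R)-2-methyl-5-[(2S)-2-methyloxiran-2-yl]oxolan-2-yl}-8-(phenylsulfonyl)-7-(propan-2-yl)octa-4,6-dien-1-ol
Product: 29 (1R,4E,6Z,10S,11R,14S)-4,10,14-trimethyl-8-(phenylsulfonyl)-7-(propan-2-yl)-11,14-epoxycyclotetradeca-4,6-diene-1,10-diol (both C8 epimers)
Conditions: LiN(SiMe3)2 (2.5 equiv), THF/DMPU, 0.002 M, −78 → 40 °C, slow addition of 28
Reagents that add atoms: none
Why: Base gives the C1 alkoxide and the allylic sulfonyl carbanion at C8, which attacks the terminal epoxide carbon C9 under high dilution (endo-mode epoxide opening, 14-membered ring). Intramolecular epoxide opening by sulfur-stabilised allylic carbanions is an established ring closure for cembranoids, and the lithium alkoxide is a far poorer nucleophile; the C8 configuration is irrelevant.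

Step 19
Reactants: 29 (1R,4E,6Z,10S,11R,14S)-4,10,14-trimethyl-8-(phenylsulfonyl)-7-(propan-2-yl)-11,14-epoxycyclotetradeca-4,6-diene-1,10-diol
Product: 30 (1R,4E,6E,10S,11R,14S)-4,10,14-trimethyl-7-(propan-2-yl)-11,14-epoxycyclotetradeca-4,6-diene-1,10-diol
Conditions: PdCl2(dppp) (cat.), LiBHEt3, THF, 0 → 23 °C
Reagents that add atoms: none
Why: Oxidative addition of zerovalent palladium to the allylic sulfone and hydride transfer from the borohydride replace the sulfonyl group by hydrogen (palladium-catalysed reductive desulfonylation). Delivery to the sulfonyl-bearing terminus C8 keeps the diene conjugated, is the least hindered mode and lies next to the C10 alkoxyborohydride, so the target diene should result.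

Step 20
Reactants: 30 (1R,4E,6E,10S,11R,14S)-4,10,14-trimethyl-7-(propan-2-yl)-11,14-epoxycyclotetradeca-4,6-diene-1,10-diol
Product: 31 (1R,4E,6E,10S,11R,14S)-10-hydroxy-4,10,14-trimethyl-7-(propan-2-yl)-11,14-epoxycyclotetradeca-4,6-dien-1-yl acetate
Conditions: Ac2O, pyridine, DMAP (cat.), CH2Cl2, 0 → 23 °C
Reagents that add atoms: acetic anhydride, CC(=O)OC(C)=O
Why: DMAP-catalysed acylation of the secondary C1 hydroxyl; the tertiary C10 hydroxyl is too hindered to react under these conditions.

## Compound list

1 | pent-4-yn-1-ol | OCCCC#C | starting material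
2 | pent-4-ynal | O=CCCC#C | intermediate
3 | methyl 2-[bis(2,2,2-trifluoroethoxy)phosphoryl]propanoate | COC(=O)C(C)P(=O)(OCC(F)(F)F)OCC(F)(F)F | starting material
4 | methyl (2Z)-2-methylhept-2-en-6-ynoate | COC(=O)/C(C)=C\CCC#C | intermediate
5 | (2Z)-2-methylhept-2-en-6-yn-1-ol | OC/C(C)=C\CCC#C | intermediate
6 | tert-butyl{[(2Z)-2-methylhept-2-en-6-yn-1-yl]oxy}diphenylsilane | CC(C)(C)[Si](OC/C(C)=C\CCC#C)(c1ccccc1)c1ccccc1 | intermediate
7 | methyl (6Z)-8-{[tert-butyl(diphenyl)silyl]oxy}-7-methyloct-6-en-2-ynoate | COC(=O)C#CCC/C=C(/C)CO[Si](c1ccccc1)(c1ccccc1)C(C)(C)C | intermediate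
8 | methyl (2Z,6Z)-8-{[tert-butyl(diphenyl)silyl]oxy}-3,7-dimethylocta-2,6-dienoate | COC(=O)/C=C(/C)CC/C=C(/C)CO[Si](c1ccccc1)(c1ccccc1)C(C)(C)C | intermediate
9 | (2Z,6Z)-8-{[tert-butyl(diphenyl)silyl]oxy}-3,7-dimethylocta-2,6-dienoic acid | OC(=O)/C=C(/C)CC/C=C(/C)CO[Si](c1ccccc1)(c1ccccc1)C(C)(C)C | intermediate
10 | (2S)-bornane-10,2-sultam | CC1(C)[C@H]2CC[C@@]13CS(=O)(=O)N[C@H]3C2 | starting material
11 | (2Z,6Z)-8-{[tert-butyl(diphenyl)silyl]oxy}-3,7-dimethylocta-2,6-dienoyl chloride | ClC(=O)/C=C(/C)CC/C=C(/C)CO[Si](c1ccccc1)(c1ccccc1)C(C)(C)C | intermediate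
12 | N-[(2Z,6Z)-8-{[tert-butyl(diphenyl)silyl]oxy}-3,7-dimethylocta-2,6-dienoyl]-(2S)-bornane-10,2-sultam | CC1(C)[C@H]2CC[C@@]13CS(=O)(=O)N(C(=O)/C=C(/C)CC/C=C(/C)CO[Si](c4ccccc4)(c4ccccc4)C(C)(C)C)[C@H]3C2 | intermediate
13 | cyclic manganate diester of 12 at C1/C14 (pentavalent manganese, potassium salt) | CC1(C)[C@H]2CC[C@@]13CS(=O)(=O)N(C(=O)[C@H]4O[Mn](=O)([O-])O[C@@]4(C)CC/C=C(/C)CO[Si](c5ccccc5)(c5ccccc5)C(C)(C)C)[C@H]3C2.[K+] | intermediate
14 | N-[(2S)-2-{(2S,5R)-5-[(2S)-1-{[tert-butyl(diphenyl)silyl]oxy}-2-hydroxypropan-2-yl]-2-methyloxolan-2-yl}-2-hydroxyacetyl]-(2S)-bornane-10,2-sultam | CC1(C)[C@H]2CC[C@@]13CS(=O)(=O)N(C(=O)[C@@H](O)[C@]4(C)CC[C@@H](O4)[C@@](C)(O)CO[Si](c5ccccc5)(c5ccccc5)C(C)(C)C)[C@H]3C2 | intermediate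
15 | (1R)-1-{(2S,5R)-5-[(2S)-1-{[tert-butyl(diphenyl)silyl]oxy}-2-hydroxypropan-2-yl]-2-methyloxolan-2-yl}ethane-1,2-diol | OC[C@@H](O)[C@]1(C)CC[C@@H](O1)[C@@](C)(O)CO[Si](c1ccccc1)(c1ccccc1)C(C)(C)C | intermediate
16 | (2R)-2-{(2S,5R)-5-[(2S)-1-{[tert-butyl(diphenyl)silyl]oxy}-2-hydroxypropan-2-yl]-2-methyloxolan-2-yl}-2-hydroxyethyl 4-methylbenzenesulfonate | Cc1ccc(cc1)S(=O)(=O)OC[C@@H](O)[C@]2(C)CC[C@@H](O2)[C@@](C)(O)CO[Si](c3ccccc3)(c3ccccc3)C(C)(C)C | intermediate
17 | (2S)-1-{[tert-butyl(diphenyl)silyl]oxy}-2-{(2R,5S)-5-methyl-5-[(2R)-oxiran-2-yl]oxolan-2-yl}propan-2-ol | C1O[C@H]1[C@]2(C)CC[C@@H](O2)[C@@](C)(O)CO[Si](c3ccccc3)(c3ccccc3)C(C)(C)C | intermediate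
18 | 1-(trimethylsilyl)propyne | CC#C[Si](C)(C)C | starting material
19 | (2S)-1-{[tert-butyl(diphenyl)silyl]oxy}-2-{(2R,5S)-5-[(1R)-1-hydroxy-5-(trimethylsilyl)pent-4-yn-1-yl]-5-methyloxolan-2-yl}propan-2-ol | C[Si](C)(C)C#CCC[C@@H](O)[C@]1(C)CC[C@@H](O1)[C@@](C)(O)CO[Si](c1ccccc1)(c1ccccc1)C(C)(C)C | intermediate
20 | (2S)-2-{(2R,5S)-5-[(1R)-1-hydroxypent-4-yn-1-yl]-5-methyloxolan-2-yl}propane-1,2-diol | C#CCC[C@@H](O)[C@]1(C)CC[C@@H](O1)[C@@](C)(O)CO | intermediate
21 | prop-2-yn-1-ol | C#CCO | starting material
22 | (2Z)-3-iodo-2-(propan-2-yl)prop-2-en-1-ol | OC/C(C(C)C)=C\I | intermediate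
23 | (2Z)-3-iodo-2-(propan-2-yl)prop-2-en-1-yl methanesulfonate | CS(=O)(=O)OC/C(C(C)C)=C\I | intermediate
24 | {[(2Z)-3-iodo-2-(propan-2-yl)prop-2-en-1-yl]sulfonyl}benzene | O=S(=O)(c1ccccc1)C/C(C(C)C)=C\I | intermediate
25 | (E)-alkenyldimethylalane from carboalumination of 20 (hydroxyls as dimethylaluminium alkoxides) | C[Al](C)/C=C(\C)CC[C@@H](O[Al](C)C)[C@]1(C)CC[C@@H](O1)[C@@](C)(O[Al](C)C)CO[Al](C)C | intermediate
26 | (2S)-2-{(2R,5S)-5-[(1R,4E,6Z)-1-hydroxy-4-methyl-8-(phenylsulfonyl)-7-(propan-2-yl)octa-4,6-dien-1-yl]-5-methyloxolan-2-yl}propane-1,2-diol | O=S(=O)(c1ccccc1)C/C(C(C)C)=C\C=C(/C)CC[C@@H](O)[C@]2(C)CC[C@@H](O2)[C@@](C)(O)CO | intermediate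
27 | (2S)-2-hydroxy-2-{(2R,5S)-5-[(1R,4E,6Z)-1-hydroxy-4-methyl-8-(phenylsulfonyl)-7-(propan-2-yl)octa-4,6-dien-1-yl]-5-methyloxolan-2-yl}propyl 4-methylbenzenesulfonate | O=S(=O)(c1ccccc1)C/C(C(C)C)=C\C=C(/C)CC[C@@H](O)[C@]2(C)CC[C@@H](O2)[C@@](C)(O)COS(=O)(=O)c1ccc(C)cc1 | intermediate
28 | (1R,4E,6Z)-4-methyl-1-{(2S,5R)-2-methyl-5-[(2S)-2-methyloxiran-2-yl]oxolan-2-yl}-8-(phenylsulfonyl)-7-(propan-2-yl)octa-4,6-dien-1-ol | O=S(=O)(c1ccccc1)C/C(C(C)C)=C\C=C(/C)CC[C@@H](O)[C@]2(C)CC[C@@H](O2)[C@]3(C)CO3 | intermediate
29 | (1R,4E,6Z,10S,11R,14S)-4,10,14-trimethyl-8-(phenylsulfonyl)-7-(propan-2-yl)-11,14-epoxycyclotetradeca-4,6-diene-1,10-diol (C8 epimers) | O[C@@H]1CC/C(C)=C/C=C(/C(C)C)C(S(=O)(=O)c3ccccc3)C[C@](C)(O)[C@H]2CC[C@]1(C)O2 | intermediate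
30 | (1R,4E,6E,10S,11R,14S)-4,10,14-trimethyl-7-(propan-2-yl)-11,14-epoxycyclotetradeca-4,6-diene-1,10-diol | O[C@@H]1CC/C(C)=C/C=C(/C(C)C)CC[C@](C)(O)[C@H]2CC[C@]1(C)O2 | intermediate
31 | (1R,4E,6E,10S,11R,14S)-10-hydroxy-4,10,14-trimethyl-7-(propan-2-yl)-11,14-epoxycyclotetradeca-4,6-dien-1-yl acetate | CC(=O)O[C@@H]1CC/C(C)=C/C=C(/C(C)C)CC[C@](C)(O)[C@H]2CC[C@]1(C)O2 | target

## Step count and least certain steps

Total: 20 steps. Longest linear sequence: 18 steps (steps 1–13 and 16–20); steps 14–15 make the side branch 24.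

**Step 9 (key step).**
- Most likely failure: erosion of face selectivity. A(1,3) strain between the carbonyl oxygen and the cis C13 methylene of the Z,β,β-disubstituted enoyl unit can populate twisted or s-trans rotamers. Manganate ester 13 may also be diverted by hydrolysis or over-oxidation before the second addition, which is slowed by the Z alkene carrying the bulky silyloxymethyl group.
- Fallback (resolution in place of auxiliary control): sets out from ester 8 and returns at triol 15. Ester 8 is submitted to the same permanganate conditions. The two syn additions still fix the relative configuration and should give the racemic cis-oxolane diol methyl ester F1. Its enantiomers are separated by preparative chromatography on a chiral stationary phase, and the 2S-configured hydroxy ester is reduced with LiBH4 to 15.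

**Step 16.**
- Most likely failure: protodemetalation of the alkenylalane by incompletely metalated hydroxyls or by the acidic sulfone CH2, methyl transfer from residual Me3Al to the iodide, and ionisation of the allylic sulfone by zerovalent palladium with loss of alkene geometry.
- Fallback (isolated partners, palladium-free coupling): sets out from 20 and 24 and returns at 26. Alane 25 is quenched with iodine to give the E-vinyl iodide F2. Iodide 24 is converted with Me3SnSnMe3 and catalytic Pd(PPh3)4 into the Z-alkenylstannane F3. F2 and F3 are joined with copper thiophene-2-carboxylate, Cu(O2CC4H3S), in N-methylpyrrolidone at 0 °C (Stille-type coupling) to give 26.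

**Step 18.**
- Most likely failure: slow SN2 attack of a hindered, delocalised carbanion on the neopentyl-like carbon C9 under high dilution. This lets oligomerisation, proton transfer, attack through the vinylogous position C6 and opening of the epoxide by the C1 alkoxide compete.
- Fallback (reversed polarity at C8–C9): sets out from 20 and returns at 30.
  - The C9/C10 diol of 20 is converted through the primary tosylate F4 into the epoxy alkyne F5 (conditions of step 17).
  - PhSNa opens F5 at C9 to the hydroxy sulfide F6, which H2O2 with catalytic (NH4)6Mo7O24 oxidises to the β-hydroxy sulfone F7 before any alkene is present.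
  - Carboalumination of F7 gives the alkenylalane F8, and palladium/zinc-catalysed coupling with iodo alcohol 22 gives the dienyl alcohol F9.
  - The primary allylic hydroxyl of F9 is converted into the chloride F10 (MsCl, LiCl, 2,4,6-collidine, DMF).
  - LiN(i-Pr)2 (3.3 equiv) forms the alkoxide-flanked α-sulfonyl carbanion at C9, which closes the ring by SN2 at the allylic chloride to give the macrocyclic sulfone F11.
  - Sodium amalgam Na(Hg) with Na2HPO4 in MeOH then removes the sulfonyl group from the saturated C9 and gives 30.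

**Step 19.**
- Most likely failure: hydride delivery to the central (C6) or remote (C4) terminus of the pentadienyl palladium intermediate, or syn/anti equilibration of that intermediate, giving transposed or geometrically isomerised dienes.
- Fallback: the detour described under step 18 (from 20 to 30) also answers this step. In it the sulfonyl group never sits on an allylic carbon and is cleaved from the saturated C9 by electron transfer, which cannot move the diene. It makes no compound beyond those of that detour.

## Further compounds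

F1 | step 9 | methyl (2S)-2-{(2S,5R)-5-[(2S)-1-{[tert-butyl(diphenyl)silyl]oxy}-2-hydroxypropan-2-yl]-2-methyloxolan-2-yl}-2-hydroxyacetate (formed as the racemate) | COC(=O)[C@@H](O)[C@]1(C)CC[C@@H](O1)[C@@](C)(O)CO[Si](c1ccccc1)(c1ccccc1)C(C)(C)C
F2 | step 16 | (2S)-2-{(2R,5S)-5-[(1R,4E)-1-hydroxy-5-iodo-4-methylpent-4-en-1-yl]-5-methyloxolan-2-yl}propane-1,2-diol | I/C=C(\C)CC[C@@H](O)[C@]1(C)CC[C@@H](O1)[C@@](C)(O)CO
F3 | step 16 | trimethyl[(1Z)-3-(phenylsulfonyl)-2-(propan-2-yl)prop-1-en-1-yl]stannane | C[Sn](C)(C)/C=C(\CS(=O)(=O)c1ccccc1)C(C)C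
F4 | step 18 | (2S)-2-hydroxy-2-{(2R,5S)-5-[(1R)-1-hydroxypent-4-yn-1-yl]-5-methyloxolan-2-yl}propyl 4-methylbenzenesulfonate | C#CCC[C@@H](O)[C@]1(C)CC[C@@H](O1)[C@@](C)(O)COS(=O)(=O)c1ccc(C)cc1
F5 | step 18 | (1R)-1-{(2S,5R)-2-methyl-5-[(2S)-2-methyloxiran-2-yl]oxolan-2-yl}pent-4-yn-1-ol | C#CCC[C@@H](O)[C@]1(C)CC[C@@H](O1)[C@]2(C)CO2
F6 | step 18 | (2R)-2-{(2R,5S)-5-[(1R)-1-hydroxypent-4-yn-1-yl]-5-methyloxolan-2-yl}-1-(phenylsulfanyl)propan-2-ol | C#CCC[C@@H](O)[C@]1(C)CC[C@@H](O1)[C@@](C)(O)CSc1ccccc1
F7 | step 18 | (2R)-2-{(2R,5S)-5-[(1R)-1-hydroxypent-4-yn-1-yl]-5-methyloxolan-2-yl}-1-(phenylsulfonyl)propan-2-ol | C#CCC[C@@H](O)[C@]1(C)CC[C@@H](O1)[C@@](C)(O)CS(=O)(=O)c1ccccc1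
F8 | step 18 | (E)-alkenyldimethylalane from carboalumination of F7 (hydroxyls as dimethylaluminium alkoxides) | C[Al](C)/C=C(\C)CC[C@@H](O[Al](C)C)[C@]1(C)CC[C@@H](O1)[C@@](C)(O[Al](C)C)CS(=O)(=O)c1ccccc1
F9 | step 18 | (2R)-2-{(2R,5S)-5-[(1R,4E,6Z)-1,8-dihydroxy-4-methyl-7-(propan-2-yl)octa-4,6-dien-1-yl]-5-methyloxolan-2-yl}-1-(phenylsulfonyl)propan-2-ol | OC/C(C(C)C)=C\C=C(/C)CC[C@@H](O)[C@]1(C)CC[C@@H](O1)[C@@](C)(O)CS(=O)(=O)c1ccccc1
F10 | step 18 | (2R)-2-{(2R,5S)-5-[(1R,4E,6Z)-8-chloro-1-hydroxy-4-methyl-7-(propan-2-yl)octa-4,6-dien-1-yl]-5-methyloxolan-2-yl}-1-(phenylsulfonyl)propan-2-ol | ClC/C(C(C)C)=C\C=C(/C)CC[C@@H](O)[C@]1(C)CC[C@@H](O1)[C@@](C)(O)CS(=O)(=O)c1ccccc1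
F11 | step 18 | (1R,4E,6E,10R,11R,14S)-4,10,14-trimethyl-9-(phenylsulfonyl)-7-(propan-2-yl)-11,14-epoxycyclotetradeca-4,6-diene-1,10-diol (C9 epimers) | O[C@@H]1CC/C(C)=C/C=C(/C(C)C)CC(S(=O)(=O)c3ccccc3)[C@](C)(O)[C@H]2CC[C@]1(C)O2
F0 | step 19 | none | none
A1 | alternative 1 | (4E,6E)-1,14:10,11-diepoxy-4,10,14-trimethyl-7-(propan-2-yl)cyclotetradeca-4,6-diene (both epoxides from E ring alkenes; configuration as in the SMILES) | [C@@H]12CC/C(C)=C/C=C(/C(C)C)CC[C@@]3(C)O[C@@H]3CC[C@@]1(C)O2
A2 | alternative 1 | (1R,4E,6E,10S,11R,14S)-4,10,14-trimethyl-7-(propan-2-yl)-11,14-epoxycyclotetradeca-4,6-diene-1,10-diol (identical with 30) | O[C@@H]1CC/C(C)=C/C=C(/C(C)C)CC[C@](C)(O)[C@H]2CC[C@]1(C)O2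
A3 | alternative 2 | 2-methylfuran | Cc1ccco1
A4 | alternative 2 | 1-methoxy-1-[(1R)-1-phenylethoxy]-2-[(triethylsilyl)oxy]but-2-ene (acetal epimers) | COC(O[C@H](C)c1ccccc1)C(O[Si](CC)(CC)CC)=CC
A5 | alternative 2 | 1,4-dimethyl-2-[(1R)-1-phenylethoxy]-8-oxabicyclo[3.2.1]oct-6-en-3-one | O=C1[C@@H](C)[C@H]2C=C[C@](C)(O2)[C@H]1O[C@H](C)c1ccccc1
A6 | alternative 3 | acyclic C9 diazoketone with phenylsulfanyl on C6, a C7=C8 methylidene and a tert-butyldimethylsilyl ether on C1 | CC(C)(C)[Si](C)(C)O[C@H](CC/C(C)=C/C(Sc1ccccc1)C(=C)C(C)C)[C@]2(C)CC[C@@H](O2)C(=O)C=[N+]=[N-]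
A7 | alternative 3 | 14-membered C10 ketone with phenylsulfanyl on C9 (C9 epimers) and a tert-butyldimethylsilyl ether on C1 | CC(C)(C)[Si](C)(C)O[C@@H]1CC/C(C)=C/C=C(/C(C)C)CC(Sc3ccccc3)C(=O)[C@H]2CC[C@]1(C)O2
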